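**Plan**

1. Numbering follows the 6H‑isochromene core (O2, C1, C3, C4, C4a, C5‑Cl, C6=O, C7, C8, C8a; lactone atoms primed). The retrosynthesis cuts C5–C6 and C7–C8 together, which removes C6, C7, the 7‑methyl and the 7‑oxygen as (R)‑lactic acid in the form of its tert‑butyl dioxolanone.
2. The cut is possible because rings A/B form a 4‑alkylidene‑4H‑pyran. O2 donates through C3=C4 and C1=C8a, so exocyclic C5 is a carbon nucleophile (pyrylium anhydrobase), while C8 is the β‑carbon of an alkylidene 2,4‑dioxooxane and thus an acceptor. This donor/acceptor pair matches the acceptor/donor pair C6/C7 of a lactate enolate.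
3. The second cut is C8=C3' (Knoevenagel), giving a 4‑(chloromethylidene)‑4H‑pyran‑3‑carbaldehyde and (S)‑6‑methyloxane‑2,4‑dione. The pyran ring (O2, C1, C3, C4, C4a, C8a) comes from chlorokojic acid: side chain by Wittig olefination, C5 by chloromethylenation of the C4a carbonyl, C8 by carbonylation of the C8a triflate.
4. Forward order: pyranone ring (purchased), then side chain, exocyclic chloroalkene and aldehyde; the lactone ring is made separately and attached; carbocycle B is closed last by a Michael addition/acylative ring closure that also frees the 7‑OH.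
5. Stereochemistry: side‑chain centre from (S)‑2‑methylbutan‑1‑ol; C6' from ethyl (S)‑3‑hydroxybutanoate; C7 from (R)‑lactic acid via the acetal centre (self‑regeneration); C8 by 1,2‑induction in the chelated Michael transition state; C3' is epimerisable.

Key step: step 11

Remark: C‑3' lies between two carbonyl groups and is configurationally labile, so it is taken to settle by enolisation in the drawn (3'R) configuration; exocyclic C=C bonds that later cease to be stereo‑elements (chloromethylidene in 12, 13, 19; alkylidene in 19) are carried as E/Z mixtures and written without descriptor.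

**Route**

Step 1
Reactants: 1 (S)-2-methylbutan-1-ol; 2 2-(triphenyl-λ5-phosphanylidene)propanal
Product: 4 (2E,4S)-2,4-dimethylhex-2-enal, via (S)-2-methylbutanal 3 (not isolated)
Conditions: TEMPO (10 mol %), PhI(OAc)2, CH2Cl2, 23 °C; then 2, toluene, 80 °C
Reagents that add atoms: none
Why: Oxoammonium oxidation (TEMPO/PhI(OAc)2) should give the α‑branched aldehyde without over‑oxidation, and in situ Wittig olefination with the stabilised ylide is E‑selective and avoids isolating the racemisation‑prone aldehyde, so the (S)‑centre from the chiral pool is kept.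

Step 2
Reactants: 5 2-(chloromethyl)-5-hydroxy-4H-pyran-4-one (chlorokojic acid)
Product: 6 6-(chloromethyl)-4-oxo-4H-pyran-3-yl trifluoromethanesulfonate
Conditions: Tf2O, 2,6-lutidine, CH2Cl2, −40 → 0 °C
Reagents that add atoms: triflic anhydride, FC(F)(F)S(=O)(=O)OS(=O)(=O)C(F)(F)F
Why: O‑Sulfonylation of the acidic enolic hydroxy group with Tf2O and a hindered base is a standard enol triflate formation, and the allylic chloride is inert at low temperature.

Step 3
Reactants: 6 6-(chloromethyl)-4-oxo-4H-pyran-3-yl trifluoromethanesulfonate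
Product: 7 [(4-oxo-5-{[(trifluoromethyl)sulfonyl]oxy}-4H-pyran-2-yl)methyl]triphenylphosphonium chloride
Conditions: PPh3, MeCN, 60 °C
Reagents that add atoms: triphenylphosphine, c1ccc(cc1)P(c1ccccc1)c1ccccc1
Why: SN2 displacement of the activated allylic chloride by the phosphine (phosphonium salt formation) should proceed cleanly, since the enol triflate does not react with PPh3 without a transition metal.

Step 4
Reactants: 7 [(4-oxo-5-{[(trifluoromethyl)sulfonyl]oxy}-4H-pyran-2-yl)methyl]triphenylphosphonium chloride; 4 (2E,4S)-2,4-dimethylhex-2-enal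
Product: 9 6-[(1E,3E,5S)-3,5-dimethylhepta-1,3-dien-1-yl]-4-oxo-4H-pyran-3-yl trifluoromethanesulfonate, via phosphonium ylide 8 (not isolated)
Conditions: K2CO3, 18-crown-6 (cat.), CH2Cl2, 23 °C
Reagents that add atoms: none
Why: Wittig olefination; the ylide is stabilised by vinylogous conjugation with the pyranone carbonyl, forms with a weak base that spares the triflate, and should give the new alkene with E geometry, completing the (1E,3E)‑diene.

Step 5
Reactants: 9 6-[(1E,3E,5S)-3,5-dimethylhepta-1,3-dien-1-yl]-4-oxo-4H-pyran-3-yl trifluoromethanesulfonate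
Product: 12 4-(chloromethylidene)-6-[(1E,3E,5S)-3,5-dimethylhepta-1,3-dien-1-yl]-4H-pyran-3-yl trifluoromethanesulfonate (E/Z mixture at the exocyclic C=C), via lithium alkoxide 10 (not isolated), via tertiary trifluoroacetate 11 (not isolated)
Conditions: ICH2Cl, MeLi·LiBr, THF, −78 °C; then (CF3CO)2O, Et3N, −78 → 0 °C
Reagents that add atoms: chloroiodomethane, ClCI
Why: LiCH2Cl generated by iodine–lithium exchange adds 1,2 to the pyranone carbonyl (carbenoid addition to a ketone), and the tertiary trifluoroacetate flanked by two enol ethers loses trifluoroacetate and a proton by way of the aromatic pyrylium ion (the classical 4‑pyranone to 4‑alkylidene‑4H‑pyran conversion), so the transient C‑4 centre is destroyed and no lasting stereocentre arises.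

Step 6
Reactants: 12 4-(chloromethylidene)-6-[(1E,3E,5S)-3,5-dimethylhepta-1,3-dien-1-yl]-4H-pyran-3-yl trifluoromethanesulfonate
Product: 13 4-(chloromethylidene)-6-[(1E,3E,5S)-3,5-dimethylhepta-1,3-dien-1-yl]-4H-pyran-3-carbaldehyde
Conditions: Pd(OAc)2 (5 mol %), Ph2P(CH2)3PPh2, CO (1 atm), HCO2Na, DMF, 70 °C
Reagents that add atoms: carbon monoxide, [C-]#[O+]
Why: Palladium‑catalysed reductive carbonylation (formylation) of an enol triflate with formate as hydride source: oxidative addition into C–OTf, CO insertion and reduction of the acyl‑palladium, while the electron‑rich vinylic C–Cl bond should react far more slowly.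

Step 7
Reactants: 14 ethyl (3S)-3-hydroxybutanoate; 15 tert-butyl acetate
Product: 17 tert-butyl (5S)-5-hydroxy-3-oxohexanoate, via lithium enolate 16 (not isolated)
Conditions: LiN(iPr)2 (excess), THF, −78 °C; then 14, −78 → −20 °C; aq. NH4Cl
Reagents that add atoms: none
Why: Cross‑Claisen condensation of excess lithium tert‑butyl acetate enolate with the β‑hydroxy ester (present as its alkoxide) is a standard route to δ‑hydroxy‑β‑keto esters, and the non‑enolisable carbinol centre is retained.

Step 8
Reactants: 17 tert-butyl (5S)-5-hydroxy-3-oxohexanoate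
Product: 18 (6S)-6-methyloxane-2,4-dione
Conditions: CF3CO2H, CH2Cl2, 23 °C
Reagents that add atoms: none
Why: Acid‑mediated cleavage of the tert‑butyl ester with δ‑lactonisation should give the β‑keto‑δ‑lactone without touching the stereocentre.

Step 9
Reactants: 13 4-(chloromethylidene)-6-[(1E,3E,5S)-3,5-dimethylhepta-1,3-dien-1-yl]-4H-pyran-3-carbaldehyde; 18 (6S)-6-methyloxane-2,4-dione
Product: 19 (6S)-3-({4-(chloromethylidene)-6-[(1E,3E,5S)-3,5-dimethylhepta-1,3-dien-1-yl]-4H-pyran-3-yl}methylidene)-6-methyloxane-2,4-dione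
Conditions: piperidine (10 mol %), AcOH (10 mol %), 4 Å MS, CH2Cl2, 0 → 23 °C
Reagents that add atoms: none
Why: Knoevenagel condensation of the acidic cyclic 1,3‑dicarbonyl with the aldehyde; the adduct is a push–pull system (pyran O‑2 donor, dione acceptor), which together with equimolar stoichiometry should suppress a second addition of 18, and any 2H‑pyran valence isomer formed by oxa‑6π closure stays in equilibrium with it.

Step 10
Reactants: 20 (R)-lactic acid; 21 2,2-dimethylpropanal (pivalaldehyde)
Product: 22 (2R,5R)-2-tert-butyl-5-methyl-1,3-dioxolan-4-one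
Conditions: TsOH·H2O (cat.), H2SO4 (cat.), pentane, reflux, Dean–Stark; crystallisation (pentane, −78 °C)
Reagents that add atoms: none
Why: Acid‑catalysed acetalisation with azeotropic removal of water gives mainly the cis‑dioxolanone, whose new acetal centre (2R) is set by the lactate centre under thermodynamic control and later stores its chirality (self‑regeneration of stereocentres).

Step 11
Reactants: 22 (2R,5R)-2-tert-butyl-5-methyl-1,3-dioxolan-4-one; 19 (6S)-3-({4-(chloromethylidene)-6-[(1E,3E,5S)-3,5-dimethylhepta-1,3-dien-1-yl]-4H-pyran-3-yl}methylidene)-6-methyloxane-2,4-dione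
Product: 27 (7S,8S)-5-chloro-3-[(1E,3E,5S)-3,5-dimethylhepta-1,3-dien-1-yl]-7-hydroxy-7-methyl-8-[(3R,6S)-6-methyl-2,4-dioxooxan-3-yl]-7,8-dihydro-6H-isochromen-6-one (target), via lithium enolate 23 (not isolated), via Michael adduct dionate 24 (not isolated), via silyl enol ether 25 (not isolated), via cyclic silyl ketal 26 (not isolated)
Conditions: LiN(iPr)2, THF, −78 °C; 19, −78 °C; then CH2Cl2, 2,6-lutidine, Me3SiOTf, −78 → −20 °C; aq. citric acid
Reagents that add atoms: none
Why: Proposed new method: enolate 23 adds to C‑8 of 19, the β‑carbon of the alkylidene 2,4‑dioxooxane, through a lithium‑chelated closed transition state to give dionate 24 (C7–C8); Me3SiOTf silylates this to 25 and then reversibly O‑silylates the dioxolanone carbonyl to a dialkoxycarbenium ion, which is attacked by C‑5, the exocyclic terminus of the 4‑alkylidene‑4H‑pyran dienol ether (C5–C6), after which loss of H‑5 to lutidine gives silyl ketal 26 and aqueous acid releases the C‑6 ketone, the 7‑OH and pivalaldehyde. The closest known reaction types are the Michael addition of lithium enolates of lactate‑derived dioxolanones, the addition of enol ethers to ester‑ or orthoester‑derived dialkoxycarbenium ions under silyl triflate activation (Mukaiyama type) and the C‑acylation of pyrylium anhydrobases (4‑methylene‑4H‑pyrans); what is new is a silyl‑activated dioxolanone as the acyl donor in this ring closure. Ring B closes by 6‑exo‑trig attack on the activated C‑6 carbonyl by an alkene whose second carbon (C‑4a) lies inside the new ring, helped by the quaternary C‑7. C‑7 is fixed by attack anti to the tert‑butyl group of the acetal, so C‑8 takes the place of the lactate hydrogen with retention; C‑8 follows from the synclinal chelated arrangement with the pyranyl group antiperiplanar to the enolate C=C and H‑8 over the dioxolanone ring; C‑3' equilibrates. The step needs 1,4‑addition at C‑8 and not 1,6‑addition at C‑1, which lithium coordination to the dione carbonyl should secure, and attack by C‑5 and not by ring carbon C‑4 or an oxygen, which is secured because silylation masks the dionate, C‑4 attack would create an anti‑Bredt bridgehead alkene, and only C‑5 attack passes through an aromatic pyrylium ion.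

**Compound list**

1 | (S)-2-methylbutan-1-ol | CC[C@H](C)CO | starting material
2 | 2-(triphenyl-λ5-phosphanylidene)propanal | CC(C=O)=P(c1ccccc1)(c1ccccc1)c1ccccc1 | starting material
3 | (S)-2-methylbutanal | CC[C@H](C)C=O | intermediate (not isolated)
4 | (2E,4S)-2,4-dimethylhex-2-enal | CC[C@H](C)/C=C(C)/C=O | intermediate
5 | 2-(chloromethyl)-5-hydroxy-4H-pyran-4-one (chlorokojic acid) | ClCC1=CC(=O)C(O)=CO1 | starting material
6 | 6-(chloromethyl)-4-oxo-4H-pyran-3-yl trifluoromethanesulfonate | ClCC1=CC(=O)C(OS(=O)(=O)C(F)(F)F)=CO1 | intermediate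
7 | [(4-oxo-5-{[(trifluoromethyl)sulfonyl]oxy}-4H-pyran-2-yl)methyl]triphenylphosphonium chloride | [Cl-].O=C1C=C(C[P+](c2ccccc2)(c2ccccc2)c2ccccc2)OC=C1OS(=O)(=O)C(F)(F)F | intermediate
8 | ylide of 7, 4-oxo-6-[(triphenyl-λ5-phosphanylidene)methyl]-4H-pyran-3-yl trifluoromethanesulfonate | O=C1C=C(C=P(c2ccccc2)(c2ccccc2)c2ccccc2)OC=C1OS(=O)(=O)C(F)(F)F | intermediate (not isolated)
9 | 6-[(1E,3E,5S)-3,5-dimethylhepta-1,3-dien-1-yl]-4-oxo-4H-pyran-3-yl trifluoromethanesulfonate | CC[C@H](C)/C=C(C)/C=C/C1=CC(=O)C(OS(=O)(=O)C(F)(F)F)=CO1 | intermediate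
10 | lithium 4-(chloromethyl)-6-[(1E,3E,5S)-3,5-dimethylhepta-1,3-dien-1-yl]-3-{[(trifluoromethyl)sulfonyl]oxy}-4H-pyran-4-olate (both epimers at C-4) | CC[C@H](C)/C=C(C)/C=C/C1=CC([O-])(CCl)C(OS(=O)(=O)C(F)(F)F)=CO1.[Li+] | intermediate (not isolated)
11 | 4-(chloromethyl)-6-[(1E,3E,5S)-3,5-dimethylhepta-1,3-dien-1-yl]-3-{[(trifluoromethyl)sulfonyl]oxy}-4H-pyran-4-yl trifluoroacetate (both epimers at C-4) | CC[C@H](C)/C=C(C)/C=C/C1=CC(CCl)(OC(=O)C(F)(F)F)C(OS(=O)(=O)C(F)(F)F)=CO1 | intermediate (not isolated)
12 | 4-(chloromethylidene)-6-[(1E,3E,5S)-3,5-dimethylhepta-1,3-dien-1-yl]-4H-pyran-3-yl trifluoromethanesulfonate (E/Z mixture at the chloromethylidene) | CC[C@H](C)/C=C(C)/C=C/C1=CC(=CCl)C(OS(=O)(=O)C(F)(F)F)=CO1 | intermediate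
13 | 4-(chloromethylidene)-6-[(1E,3E,5S)-3,5-dimethylhepta-1,3-dien-1-yl]-4H-pyran-3-carbaldehyde (E/Z mixture at the chloromethylidene) | CC[C@H](C)/C=C(C)/C=C/C1=CC(=CCl)C(C=O)=CO1 | intermediate
14 | ethyl (3S)-3-hydroxybutanoate | CCOC(=O)C[C@H](C)O | starting material
15 | tert-butyl acetate | CC(=O)OC(C)(C)C | starting material
16 | lithium 1-(tert-butoxy)ethen-1-olate | [Li+].[O-]C(=C)OC(C)(C)C | intermediate (not isolated)
17 | tert-butyl (5S)-5-hydroxy-3-oxohexanoate | C[C@H](O)CC(=O)CC(=O)OC(C)(C)C | intermediate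
18 | (6S)-6-methyloxane-2,4-dione | C[C@H]1CC(=O)CC(=O)O1 | intermediate
19 | (6S)-3-({4-(chloromethylidene)-6-[(1E,3E,5S)-3,5-dimethylhepta-1,3-dien-1-yl]-4H-pyran-3-yl}methylidene)-6-methyloxane-2,4-dione (E/Z mixtures at both exocyclic C=C bonds) | CC[C@H](C)/C=C(C)/C=C/C1=CC(=CCl)C(C=C2C(=O)C[C@H](C)OC2=O)=CO1 | intermediate
20 | (R)-lactic acid | C[C@@H](O)C(O)=O | starting material
21 | 2,2-dimethylpropanal (pivalaldehyde) | CC(C)(C)C=O | starting material
22 | (2R,5R)-2-tert-butyl-5-methyl-1,3-dioxolan-4-one (cis) | C[C@H]1O[C@@H](C(C)(C)C)OC1=O | intermediate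
23 | lithium (2R)-2-tert-butyl-5-methyl-1,3-dioxol-4-olate | CC1=C([O-])O[C@H](C(C)(C)C)O1.[Li+] | intermediate (not isolated)
24 | lithium dionate of the Michael adduct: C-8 bears the pyranyl group, the dioxolanone (through C-7, tert-butyl cis to the 7-methyl) and the lactone enolate; C-7 and C-8 configured as in 27 | CC[C@H](C)/C=C(C)/C=C/C1=CC(=CCl)C(=CO1)[C@@H]([C@]2(C)O[C@@H](C(C)(C)C)OC2=O)C3=C([O-])C[C@H](C)OC3=O.[Li+] | intermediate (not isolated)
25 | 4'-O-trimethylsilyl enol ether of the Michael adduct (stereocentres as in 24) | CC[C@H](C)/C=C(C)/C=C/C1=CC(=CCl)C(=CO1)[C@@H]([C@]2(C)O[C@@H](C(C)(C)C)OC2=O)C3=C(O[Si](C)(C)C)C[C@H](C)OC3=O | intermediate (not isolated)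
26 | cyclised silyl ketal: ring B closed, C-6 carries OSiMe3 and the acetal oxygen of a cis-fused 2-tert-butyl-1,3-dioxolane spanning O-6/O-7, lactone as trimethylsilyl enol ether; C-7 and C-8 as in 27 | CC[C@H](C)/C=C(C)/C=C/C1=CC2=C(Cl)[C@@]3(O[Si](C)(C)C)O[C@H](C(C)(C)C)O[C@@]3(C)[C@@H](C4=C(O[Si](C)(C)C)C[C@H](C)OC4=O)C2=CO1 | intermediate (not isolated)
27 | (7S,8S)-5-chloro-3-[(1E,3E,5S)-3,5-dimethylhepta-1,3-dien-1-yl]-7-hydroxy-7-methyl-8-[(3R,6S)-6-methyl-2,4-dioxooxan-3-yl]-7,8-dihydro-6H-isochromen-6-one | CC[C@H](C)/C=C(C)/C=C/C1=CC2=C(Cl)C(=O)[C@@](C)(O)[C@@H]([C@@H]3C(=O)C[C@H](C)OC3=O)C2=CO1 | target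

**Step count and risks**

Total step count: 11. Longest linear sequence: 7 steps (5 → 6 → 7 → 9 → 12 → 13 → 19 → 27).

Steps most likely to fail:

Step 11 (proposed new method). The acylative ring closure may stall at the silylated Michael adduct or be diverted by ionisation of the acetal C–O bond of the silyl‑activated dioxolanone. In the Michael stage, facial selectivity at C‑8 may be poor, or 1,6‑addition at C‑1 may compete. The fallback uses known chemistry, sets out from 22 and 19 and comes back at 27. The Michael addition is run alone (LiN(iPr)2, THF, −78 °C, AcOH quench) and the neutral Michael adduct F1 is isolated and purified at the stage where C‑7 and C‑8 are set. LiOH in aqueous THF at 0 °C cleaves the dioxolanone to the α‑hydroxy acid F2 with loss of pivalaldehyde. 1‑Chloro‑N,N,2‑trimethylprop‑1‑en‑1‑amine converts this under neutral conditions into the acid chloride F3, which in the presence of 2,6‑lutidine acylates C‑5 intramolecularly (acylation of a pyrylium anhydrobase by an acid chloride) and after loss of HCl gives 27.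

Step 5. The carbenoid may attack the sulfur of the triflate or add in conjugate fashion to the pyranone, or decompose before it adds. The fallback sets out from 9 and comes back at 12 without a nucleophilic organometallic. Carbonyl methylenation with Cp2TiMe2 (toluene, 65 °C) gives the 4‑methylidene‑4H‑pyran triflate F4. Its nucleophilic exocyclic carbon is then chlorinated with N‑chlorosuccinimide and Et3N (CH2Cl2, −78 °C; electrophilic substitution of an anhydrobase) to give 12.

Step 6. Reduction of the palladium intermediate before CO insertion (loss of the triflate as C–H) or sluggish oxidative addition into the electron‑rich enol triflate may prevail. The fallback sets out from 12 and comes back at 13. Stille coupling with Bu3SnCH2OH (Pd(PPh3)4, LiCl, dioxane, 80 °C) gives the allylic alcohol F5, which MnO2 in CH2Cl2 oxidises to the aldehyde 13.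

**Further compounds**

F1 | step 11 | neutral Michael adduct of 22 and 19 (dioxolanone intact, C-7 and C-8 as in 27, C-3' epimers/enol) | CC[C@H](C)/C=C(C)/C=C/C1=CC(=CCl)C(=CO1)[C@@H]([C@]2(C)O[C@@H](C(C)(C)C)OC2=O)C3C(=O)C[C@H](C)OC3=O
F2 | step 11 | α-hydroxy acid from F1: 2-hydroxy-2-methyl-3-(pyranyl)-3-(6-methyl-2,4-dioxooxan-3-yl)propanoic acid, C-7 and C-8 as in 27 | CC[C@H](C)/C=C(C)/C=C/C1=CC(=CCl)C(=CO1)[C@@H]([C@](C)(O)C(O)=O)C2C(=O)C[C@H](C)OC2=O
F3 | step 11 | acid chloride of F2 | CC[C@H](C)/C=C(C)/C=C/C1=CC(=CCl)C(=CO1)[C@@H]([C@](C)(O)C(Cl)=O)C2C(=O)C[C@H](C)OC2=O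
F4 | step 5 | 6-[(1E,3E,5S)-3,5-dimethylhepta-1,3-dien-1-yl]-4-methylidene-4H-pyran-3-yl trifluoromethanesulfonate | CC[C@H](C)/C=C(C)/C=C/C1=CC(=C)C(OS(=O)(=O)C(F)(F)F)=CO1
F5 | step 6 | {4-(chloromethylidene)-6-[(1E,3E,5S)-3,5-dimethylhepta-1,3-dien-1-yl]-4H-pyran-3-yl}methanol | CC[C@H](C)/C=C(C)/C=C/C1=CC(=CCl)C(CO)=CO1
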